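Compound numbers 1–22 are those of the steps below and are used in every section.

## The problem

The target is a (2S)-flavanone whose ring A is a fully substituted phloroglucinol. C4a carries the ring C carbonyl, C8a the ring oxygen O1, C5 and C7 free hydroxyls, and C8 a 5-hydroxy-5-methyl-2-(prop-1-en-2-yl)hexyl chain. Two stereocentres must be set, C2 of ring C (S) and C2'' of the side chain (R). They are separated by an aromatic ring and five bonds, so neither can direct the other and each needs its own external control. Ring C must close through the oxygen on C8a and not through the constitutionally similar oxygen on C5, otherwise the 6-substituted isomer forms; the three ring A oxygens therefore have to be told apart. The molecule is fragile: strong acid adds the C7 hydroxyl across the isopropenyl group and ionises the tertiary alcohol, and base opens ring C to the 2'-hydroxychalcone and so epimerises C2, an opening made easier by the electron-rich ring B. The enabling feature is the benzylic CH2 (C1'') on C8: it lies ortho to a phenolic oxygen and is bonded to C2'', the pattern left when a carbon nucleophile adds to the CH2 terminus of an ortho-quinone methide. If that nucleophile is an aldehyde enamine, the aldehyde carbon arrives next to C2'' and can become the isopropenyl carbon, while the phenol oxygen that closes onto it is marked as the future O1.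

## Retrosynthesis

**22 from 21.** The last cut removes the three methoxymethyl ethers (O5, O7, O4') and the triethylsilyl ether of the tertiary alcohol. Acetal ethers are preferred to benzyl ethers (hydrogenolysis would saturate the isopropenyl group), to allyl ethers (C-allylation of the phloroglucinol nucleus at the outset) and to aryl silyl ethers (lost in the hydroxide-mediated condensation). Compound 21 is no simpler in skeleton, but it tolerates base and nucleophiles. The forward reaction must be dilute acid at ambient temperature.

**21 from 20.** The O1–C2 bond is cut in the oxa-Michael sense. Chalcone 20 has one free hydroxyl only, the one flanked by the acyl group and the side chain, so closure can give only the 8-substituted flavanone. The neighbouring cuts (C2–aryl by conjugate arylation of a chromone, or C2–C3) would need an ortho-substituted electron-rich aryl nucleophile or a carbene. The precursor has lost ring C and the C2 centre. The forward step must select one face of the enone β-carbon under catalyst control and be mild enough that the product does not re-open.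

**20 from 17 and 19.** The enone C=C bond (future C2–C3) is cut in the aldol sense into acetophenone 17 and aldehyde 19; 19 comes from 18 by etherification. This is the most convergent cut and halves the molecule. The 4'-hydroxyl must be masked so that the aldehyde is not deactivated as a phenoxide. The forward step needs everything to survive hydroxide, which holds because C2'' no longer has an acidifying neighbour.

**17 from 14 through 16 and 15.** The C4a–C4 bond is cut. Friedel–Crafts or Fries acylation would cleave the acetals, add the phenol to the isopropenyl group and fail to distinguish the two free ring positions. Directed lithiation would go between the two acetal oxygens, the future C6. The magnesium phenoxide of 14 delivers a one-carbon electrophile only to the single free ortho position, giving aldehyde 15; methyl addition (16) and benzylic oxidation give 17. Three steps for one acetyl group are the price of regiocontrol. Precursor 14 is a simple trisubstituted phenol.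

**14 from 10 through 13, 12 and 11.** The isopropenyl group is cut first at C=CH2 (methylenation of methyl ketone 13), then at C–CH3 (methyl addition to the N-methoxy-N-methylamide 12, formed in the flask from lactone 11). This traces the isopropenyl carbon back to the lactol carbon of 10. Passing through the lactone avoids oxidising a secondary alcohol beside a free, very electron-rich phenol. Because C2'' is α to a carbonyl in 11–13, each forward step must be non-enolising.

**10 from 4 and 8 through 9.** The C1''–C2'' bond and the O1–C(lactol) bond are cut together. A 2,4,6-trioxygenated benzyl halide is not a usable alkylating agent, whereas the same carbon is easily reached as quinone methide 9 from sulfone 4. The enamine of aldehyde 8 sets C2'' catalytically, and the ring-closing oxygen is labelled as O1, which later makes steps 11 and 16 regiospecific. Both precursors are achiral and small. The forward step needs the enamine to outrun all other nucleophiles and needs clean facial bias of an E-enamine.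

**4 from 1; 8 from 5.** Sulfone 4 is cut at C–S back to salicyl alcohol 3, aldehyde 2 and commercial 1; the hydrogen-bonded ortho-hydroxyl of 1 stays free, which gives the pattern needed. Aldehyde 8 is cut at the two C–CH3 bonds of the carbinol back to lactone 5 through diol 6 and bis-silyl ether 7. The forward steps are routine; the only demand is oxidation of the primary position of 7 without touching the tertiary silyl ether.

## Roads not taken

Alternative 1: Ring A itself would be disconnected (C8a–C8, C7–C6 and the closing C4a–C8a bond) by a Danheiser benzannulation.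
- **Forward step:** Siloxyalkyne A2 would be made from (R)-limonene A4 by cleavage of the ring alkene, chain adjustment and ester-to-ynol-ether homologation. Heating A2 with cyclobutenone A3 would give phenol A1 through a ketene, a (2+2) addition, a four-electron ring opening and a six-electron closure.
- **Merits:** C2'' comes from the chiral pool with the correct (R) configuration and does not depend on any catalyst. In this respect the route is better than the chosen one. The three ring A oxygens are also born different.
- **Weak points:** A2 needs roughly eight steps from A4, including selective cleavage of the trisubstituted alkene beside the isopropenyl group and differentiation of an aldehyde from a ketone. The ketene intermediates may be intercepted by the pendant alkene. The silyl ether on O7 would not survive the later hydroxide condensation. A1 stands only at the stage of phenol 14, so all of steps 11–17 still lie ahead.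
- **Comparison:** The chosen plan reaches 14 in ten steps (longest line seven) from achiral commodity compounds and does not have to build an aromatic ring. Against the pool-derived centre it sets catalyst control at an unhindered α-methylene aldehyde, normally a favourable case, plus an auxiliary fallback.

Alternative 2: Ring C would be cut at C3–C4 and O1–C2 in a (4+2) sense.
- **Forward step:** Salicylaldehyde A6 (the desilylated analogue of 15) would be converted under a chiral Brønsted acid into its 4-methoxy quinone methide A8. Cycloaddition with styrene A7 would give the 2,4-cis 4-methoxyflavan A5 with C2 set.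
- **Merits:** Ring C forms in one step from the aldehyde stage instead of four. C2 is fixed in an irreversible cycloaddition, which is more secure than the reversible addition of step 16.
- **Weak points:** A5 has the wrong oxidation level at C4, and correcting it takes at least two steps through an ionisation-prone benzylic ether, beside the isopropenyl group and a free ring B phenol. The acid that generates A8 endangers the acetals, the tertiary alcohol and the isopropenyl group of A6. A7 is a para-hydroxystyrene that oligomerises under acid. Chiral-acid control of 4-alkoxy quinone methides is less charted than that of 4-aryl ones. C2'' is not addressed, so A6 would still be made by steps 1–11.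
- **Comparison:** The chosen plan has the correct C4 oxidation level from the start and stays basic or neutral once the isopropenyl group is present. It concedes that its own C2-forming step is the less secure of the two and answers with a resolution fallback.

Alternative 3: Ring C would be cut at C2–C3.
- **Forward step:** Diazomethyl ketone A10, carrying ring B as a benzyl ether on O1, would be decomposed by a chiral dirhodium tetracarboxylate (Rh2L4). Insertion of the carbene into the benzylic C–H bond would close ring C, set C2 and give the fully silylated flavanone A9.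
- **Merits:** The C–C closure is irreversible. The all-silyl protection is removable with fluoride, which is gentler to the isopropenyl group than the acid of step 17; in this respect the route is better.
- **Weak points:** Acceptor-only carbenes are poorly selective. The ether oxygen next to the carbene favours oxonium ylide formation and a 1,2-shift to a 2-benzylbenzofuranone. The electron-rich ring B invites aromatic cycloaddition, and the isopropenyl group can be cyclopropanated. A10 needs a hindered C4a carboxylic acid, a diazoalkane acylation and a selective O1 benzylation, which is longer than steps 11–13. C2'' is again left open.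
- **Comparison:** The chosen plan builds ring C with classical reactions whose single open question is facial selectivity. It offers a silyl-transfer fallback for the deprotection.

Key step: step 7

Assumption: the sense of induction in step 7 (by analogy with other α-functionalisations under the same catalyst) and in step 16 is assigned by analogy; if either proves opposite, the enantiomeric or pseudoenantiomeric catalyst is used with no other change.

## Route

Step 1
Reactants: 1 2,4,6-trihydroxybenzaldehyde
Product: 2 2-hydroxy-4,6-bis(methoxymethoxy)benzaldehyde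
Conditions: MOMCl (2.2 equiv), iPr2NEt (3 equiv), CH2Cl2, 0 °C to rt
Reagents that add atoms: chloromethyl methyl ether, COCCl
Why: Selective O-alkylation (acetal ether formation): the 4-hydroxyl and one ortho-hydroxyl react, while the remaining ortho-hydroxyl is held in a hydrogen bond to the formyl group and stays free; the hard electrophile avoids C-alkylation.

Step 2
Reactants: 2 2-hydroxy-4,6-bis(methoxymethoxy)benzaldehyde
Product: 3 2-(hydroxymethyl)-3,5-bis(methoxymethoxy)phenol
Conditions: NaBH4, MeOH/THF, 0 °C
Reagents that add atoms: none
Why: Hydride reduction of an aromatic aldehyde; the ionisation-prone salicyl alcohol is carried on without storage.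

Step 3
Reactants: 3 2-(hydroxymethyl)-3,5-bis(methoxymethoxy)phenol
Product: 4 3,5-bis(methoxymethoxy)-2-[(4-methylbenzenesulfonyl)methyl]phenol
Conditions: TolSO2Na (2 equiv), AcOH (3 equiv), THF/H2O, rt
Reagents that add atoms: sodium 4-methylbenzenesulfinate, Cc1ccc(cc1)S(=O)[O-].[Na+]
Why: Substitution through the benzylic cation or quinone methide: the trioxygenated benzylic alcohol ionises under acetate buffering and is captured at sulfur, the sulfone being the thermodynamic product; the buffered medium spares the acetals.

Step 4
Reactants: 5 δ-valerolactone (oxan-2-one)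
Product: 6 5-methylhexane-1,5-diol
Conditions: MeMgBr (2.5 equiv), THF, 0 °C to rt; aq NH4Cl
Reagents that add atoms: methylmagnesium bromide, C[Mg]Br
Why: Double Grignard addition to a lactone with ring opening gives the tertiary carbinol and the primary alcohol.

Step 5
Reactants: 6 5-methylhexane-1,5-diol
Product: 7 5-methyl-1,5-bis(triethylsilyloxy)hexane
Conditions: TESOTf (2.5 equiv), 2,6-lutidine, CH2Cl2, −78 to 0 °C
Reagents that add atoms: triethylsilyl trifluoromethanesulfonate, CC[Si](CC)(CC)OS(=O)(=O)C(F)(F)F
Why: Silylation with a silyl triflate, which is needed for the tertiary hydroxyl; both hydroxyls are capped.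

Step 6
Reactants: 7 5-methyl-1,5-bis(triethylsilyloxy)hexane
Product: 8 5-methyl-5-(triethylsilyloxy)hexanal
Conditions: (COCl)2, DMSO, CH2Cl2, −78 to −30 °C; Et3N, −78 °C to rt
Reagents that add atoms: none
Why: Swern oxidation applied directly to the silyl ether: the primary triethylsilyl ether is cleaved by the chlorosulfonium species and oxidised in the same flask, while the hindered tertiary silyl ether is inert.

Step 7
Reactants: 4 3,5-bis(methoxymethoxy)-2-[(4-methylbenzenesulfonyl)methyl]phenol; 8 5-methyl-5-(triethylsilyloxy)hexanal (1.5 equiv)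
Product: 10 (3R)-5,7-bis(methoxymethoxy)-3-[3-methyl-3-(triethylsilyloxy)butyl]chroman-2-ol as a mixture of anomers, via ortho-quinone methide 9 (not isolated)
Conditions: (S)-α,α-diphenylprolinol trimethylsilyl ether (20 mol %), K2CO3 (1.5 equiv), CH2Cl2, 0 °C to rt
Reagents that add atoms: none
Why: K2CO3 deprotonates the phenol of 4, and 1,4-elimination of sulfinate releases quinone methide 9 slowly from the solid–liquid mixture. Aldehyde 8 condenses with the amine to the E-enamine, whose α-carbon adds to the exocyclic CH2 of 9 through the face remote from the diphenyl(silyloxy)methyl group; this re-aromatises ring A and forms the C1''–C2'' bond. The phenoxide then closes onto the iminium carbon in a 6-exo-trig step (the two events may merge into an asynchronous hetero-Diels–Alder addition), and hydrolysis of the N,O-aminal releases lactol 10 and the catalyst. The closest known reaction type is the aminocatalytic formal (4+2) addition of aldehydes to quinone methides generated in situ from 2-(sulfonylmethyl)phenols, which gives 3-substituted chroman-2-ols. C2'' is the only controlled new centre; since the CH2 terminus is not stereogenic, its configuration depends only on enamine geometry and facial shielding, and the (S)-catalyst is expected to give (R), while the anomeric centre is uncontrolled and is erased in step 8. The step needs the enamine to capture 9 faster than sulfinate, the amine or the C-nucleophilic phenoxide of 4 can; slow release of 9, excess 8, the bulk of the amine and the tempering effect of the two donor oxygens on 9 secure this. The lactol ring then shields C2'' from re-enolisation.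

Step 8
Reactants: 10 (3R)-5,7-bis(methoxymethoxy)-3-[3-methyl-3-(triethylsilyloxy)butyl]chroman-2-ol
Product: 11 (3R)-5,7-bis(methoxymethoxy)-3-[3-methyl-3-(triethylsilyloxy)butyl]chroman-2-one
Conditions: DMP (1,1,1-triacetoxy-1,1-dihydro-1,2-benziodoxol-3(1H)-one, 1.5 equiv), NaHCO3, CH2Cl2, 0 °C to rt
Reagents that add atoms: none
Why: Periodinane oxidation of a lactol to the lactone; no free phenol meets the oxidant, both anomers converge, and the buffered neutral medium does not enolise C3.

Step 9
Reactants: 11 (3R)-5,7-bis(methoxymethoxy)-3-[3-methyl-3-(triethylsilyloxy)butyl]chroman-2-one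
Product: 13 (3R)-3-{[2-hydroxy-4,6-bis(methoxymethoxy)phenyl]methyl}-6-methyl-6-(triethylsilyloxy)heptan-2-one, via Weinreb amide 12 (not isolated)
Conditions: MeNHOMe·HCl (2 equiv), iPrMgCl (4 equiv), THF, −20 °C; then MeMgBr (3 equiv), −20 to 0 °C; aq NH4Cl
Reagents that add atoms: methylmagnesium bromide, C[Mg]Br
Why: Weinreb ketone synthesis in one flask: the chloromagnesium amide opens the aryl lactone, and the chelated adduct formed with MeMgBr stops at the ketone stage; at low temperature the α-centre is not deprotonated. Compound 13 may sit partly as its cyclic hemiketal.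

Step 10
Reactants: 13 (3R)-3-{[2-hydroxy-4,6-bis(methoxymethoxy)phenyl]methyl}-6-methyl-6-(triethylsilyloxy)heptan-2-one
Product: 14 3,5-bis(methoxymethoxy)-2-[(2R)-5-methyl-2-(prop-1-en-2-yl)-5-(triethylsilyloxy)hexyl]phenol
Conditions: Cp2TiMe2 (3 equiv), toluene/THF, 65 °C, dark
Reagents that add atoms: dimethyltitanocene, [CH3-].[CH3-].[Ti+4].c1cc[cH-]c1.c1cc[cH-]c1
Why: Petasis methylenation (titanium methylidene, olefination through an oxatitanacyclobutane); it is non-basic, so C2'' is not enolised, and the phenol merely consumes one equivalent as a titanium aryloxide that is hydrolysed on work-up.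

Step 11
Reactants: 14 3,5-bis(methoxymethoxy)-2-[(2R)-5-methyl-2-(prop-1-en-2-yl)-5-(triethylsilyloxy)hexyl]phenol
Product: 15 2-hydroxy-4,6-bis(methoxymethoxy)-3-[(2R)-5-methyl-2-(prop-1-en-2-yl)-5-(triethylsilyloxy)hexyl]benzaldehyde
Conditions: MgCl2 (2 equiv), Et3N (4 equiv), (CH2O)n (6 equiv), THF, reflux
Reagents that add atoms: paraformaldehyde (as formaldehyde), C=O
Why: Magnesium-mediated ortho-formylation (Casnati–Skattebøl): the magnesium phenoxide delivers formaldehyde through a chelated transition state to the only free ortho position, the future C4a, and a second formaldehyde accepts hydride; the position between the two acetal oxygens is not touched.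

Step 12
Reactants: 15 2-hydroxy-4,6-bis(methoxymethoxy)-3-[(2R)-5-methyl-2-(prop-1-en-2-yl)-5-(triethylsilyloxy)hexyl]benzaldehyde
Product: 16 2-(1-hydroxyethyl)-3,5-bis(methoxymethoxy)-6-[(2R)-5-methyl-2-(prop-1-en-2-yl)-5-(triethylsilyloxy)hexyl]phenol (both carbinol epimers)
Conditions: MeMgBr (3 equiv), THF, −78 to 0 °C; aq NH4Cl
Reagents that add atoms: methylmagnesium bromide, C[Mg]Br
Why: Grignard addition to the aldehyde after deprotonation of the phenol; the new carbinol centre is uncontrolled and is removed in step 13.

Step 13
Reactants: 16 2-(1-hydroxyethyl)-3,5-bis(methoxymethoxy)-6-[(2R)-5-methyl-2-(prop-1-en-2-yl)-5-(triethylsilyloxy)hexyl]phenol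
Product: 17 1-{2-hydroxy-4,6-bis(methoxymethoxy)-3-[(2R)-5-methyl-2-(prop-1-en-2-yl)-5-(triethylsilyloxy)hexyl]phenyl}ethan-1-one
Conditions: MnO2 (activated, excess), CH2Cl2, rt
Reagents that add atoms: none
Why: MnO2 oxidation of an activated benzylic alcohol; the alkene and the silyl ether are left alone, and the product phenol is stabilised by chelation to the new carbonyl.

Step 14
Reactants: 18 4-hydroxy-2-methoxybenzaldehyde
Product: 19 2-methoxy-4-(methoxymethoxy)benzaldehyde
Conditions: MOMCl (1.3 equiv), iPr2NEt (2 equiv), CH2Cl2, 0 °C to rt
Reagents that add atoms: chloromethyl methyl ether, COCCl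
Why: Phenol etherification (acetal ether formation); a free 4-hydroxyl would deactivate the aldehyde as its phenoxide in step 15.

Step 15
Reactants: 17 1-{2-hydroxy-4,6-bis(methoxymethoxy)-3-[(2R)-5-methyl-2-(prop-1-en-2-yl)-5-(triethylsilyloxy)hexyl]phenyl}ethan-1-one; 19 2-methoxy-4-(methoxymethoxy)benzaldehyde
Product: 20 (2E)-1-{2-hydroxy-4,6-bis(methoxymethoxy)-3-[(2R)-5-methyl-2-(prop-1-en-2-yl)-5-(triethylsilyloxy)hexyl]phenyl}-3-[2-methoxy-4-(methoxymethoxy)phenyl]prop-2-en-1-one
Conditions: KOH (aq 50 %, excess), EtOH, 0 °C to rt; neutralise cold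
Reagents that add atoms: none
Why: Claisen–Schmidt condensation (crossed aldol, then E1cB dehydration) gives the E-enone; in strong alkali the chelated phenoxide does not cyclise appreciably, and C2'' has no acidifying neighbour.

Step 16
Reactants: 20 (2E)-1-{2-hydroxy-4,6-bis(methoxymethoxy)-3-[(2R)-5-methyl-2-(prop-1-en-2-yl)-5-(triethylsilyloxy)hexyl]phenyl}-3-[2-methoxy-4-(methoxymethoxy)phenyl]prop-2-en-1-one
Product: 21 (2S)-5,7-bis(methoxymethoxy)-2-[2-methoxy-4-(methoxymethoxy)phenyl]-8-[(2R)-5-methyl-2-(prop-1-en-2-yl)-5-(triethylsilyloxy)hexyl]chroman-4-one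
Conditions: 1-[3,5-bis(trifluoromethyl)phenyl]-3-[(9R)-6'-methoxycinchonan-9-yl]thiourea (the thiourea of 9-amino-9-deoxy-epi-quinidine, 20 mol %), toluene, −20 °C to rt; stopped before equilibrium
Reagents that add atoms: none
Why: Enantioselective intramolecular oxa-Michael addition (6-endo-trig): the quinuclidine deprotonates the phenol while the thiourea binds the enone carbonyl, so the ion pair closes on one face of the β-carbon and sets C2. C2'' is too remote to interfere, and since only the hydroxyl between C8 and the acyl group is free, only the 8-substituted flavanone can form.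

Step 17
Reactants: 21 (2S)-5,7-bis(methoxymethoxy)-2-[2-methoxy-4-(methoxymethoxy)phenyl]-8-[(2R)-5-methyl-2-(prop-1-en-2-yl)-5-(triethylsilyloxy)hexyl]chroman-4-one
Product: 22 (2S)-5,7-dihydroxy-2-(4-hydroxy-2-methoxyphenyl)-8-[(2R)-5-hydroxy-5-methyl-2-(prop-1-en-2-yl)hexyl]chroman-4-one
Conditions: HCl (2 M aq), MeOH/THF, rt
Reagents that add atoms: none
Why: Acid-catalysed solvolysis of the three acetals and the silyl ether; dilute acid at room temperature is chosen to stay below the threshold for addition of the C7 hydroxyl to the isopropenyl group and for opening of ring C.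

## Compound list

1 | 2,4,6-trihydroxybenzaldehyde | O=Cc1c(O)cc(O)cc1O | starting material
2 | 2-hydroxy-4,6-bis(methoxymethoxy)benzaldehyde | O=Cc1c(O)cc(OCOC)cc1OCOC | intermediate
3 | 2-(hydroxymethyl)-3,5-bis(methoxymethoxy)phenol | OCc1c(O)cc(OCOC)cc1OCOC | intermediate
4 | 3,5-bis(methoxymethoxy)-2-[(4-methylbenzenesulfonyl)methyl]phenol | Cc1ccc(cc1)S(=O)(=O)Cc1c(O)cc(OCOC)cc1OCOC | intermediate
5 | δ-valerolactone (oxan-2-one) | O=C1CCCCO1 | starting material
6 | 5-methylhexane-1,5-diol | CC(C)(O)CCCCO | intermediate
7 | 5-methyl-1,5-bis(triethylsilyloxy)hexane | CC[Si](CC)(CC)OCCCCC(C)(C)O[Si](CC)(CC)CC | intermediate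
8 | 5-methyl-5-(triethylsilyloxy)hexanal | CC[Si](CC)(CC)OC(C)(C)CCCC=O | intermediate
9 | 3,5-bis(methoxymethoxy)-6-methylidenecyclohexa-2,4-dien-1-one (ortho-quinone methide, not isolated) | C=C1C(=O)C=C(OCOC)C=C1OCOC | intermediate
10 | (3R)-5,7-bis(methoxymethoxy)-3-[3-methyl-3-(triethylsilyloxy)butyl]chroman-2-ol (anomeric mixture) | OC1Oc2cc(OCOC)cc(OCOC)c2C[C@H]1CCC(C)(C)O[Si](CC)(CC)CC | intermediate
11 | (3R)-5,7-bis(methoxymethoxy)-3-[3-methyl-3-(triethylsilyloxy)butyl]chroman-2-one | O=C1Oc2cc(OCOC)cc(OCOC)c2C[C@H]1CCC(C)(C)O[Si](CC)(CC)CC | intermediate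
12 | (2R)-2-{[2-hydroxy-4,6-bis(methoxymethoxy)phenyl]methyl}-N-methoxy-N,5-dimethyl-5-(triethylsilyloxy)hexanamide (not isolated) | CON(C)C(=O)[C@@H](Cc1c(O)cc(OCOC)cc1OCOC)CCC(C)(C)O[Si](CC)(CC)CC | intermediate
13 | (3R)-3-{[2-hydroxy-4,6-bis(methoxymethoxy)phenyl]methyl}-6-methyl-6-(triethylsilyloxy)heptan-2-one | CC(=O)[C@@H](Cc1c(O)cc(OCOC)cc1OCOC)CCC(C)(C)O[Si](CC)(CC)CC | intermediate
14 | 3,5-bis(methoxymethoxy)-2-[(2R)-5-methyl-2-(prop-1-en-2-yl)-5-(triethylsilyloxy)hexyl]phenol | C=C(C)[C@@H](Cc1c(O)cc(OCOC)cc1OCOC)CCC(C)(C)O[Si](CC)(CC)CC | intermediate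
15 | 2-hydroxy-4,6-bis(methoxymethoxy)-3-[(2R)-5-methyl-2-(prop-1-en-2-yl)-5-(triethylsilyloxy)hexyl]benzaldehyde | C=C(C)[C@@H](Cc1c(O)c(C=O)c(OCOC)cc1OCOC)CCC(C)(C)O[Si](CC)(CC)CC | intermediate
16 | 2-(1-hydroxyethyl)-3,5-bis(methoxymethoxy)-6-[(2R)-5-methyl-2-(prop-1-en-2-yl)-5-(triethylsilyloxy)hexyl]phenol (carbinol epimers) | C=C(C)[C@@H](Cc1c(O)c(C(C)O)c(OCOC)cc1OCOC)CCC(C)(C)O[Si](CC)(CC)CC | intermediate
17 | 1-{2-hydroxy-4,6-bis(methoxymethoxy)-3-[(2R)-5-methyl-2-(prop-1-en-2-yl)-5-(triethylsilyloxy)hexyl]phenyl}ethan-1-one | C=C(C)[C@@H](Cc1c(O)c(C(C)=O)c(OCOC)cc1OCOC)CCC(C)(C)O[Si](CC)(CC)CC | intermediate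
18 | 4-hydroxy-2-methoxybenzaldehyde | COc1cc(O)ccc1C=O | starting material
19 | 2-methoxy-4-(methoxymethoxy)benzaldehyde | COCOc1ccc(C=O)c(OC)c1 | intermediate
20 | (2E)-1-{2-hydroxy-4,6-bis(methoxymethoxy)-3-[(2R)-5-methyl-2-(prop-1-en-2-yl)-5-(triethylsilyloxy)hexyl]phenyl}-3-[2-methoxy-4-(methoxymethoxy)phenyl]prop-2-en-1-one | C=C(C)[C@@H](Cc1c(O)c(C(=O)/C=C/c2ccc(OCOC)cc2OC)c(OCOC)cc1OCOC)CCC(C)(C)O[Si](CC)(CC)CC | intermediate
21 | (2S)-5,7-bis(methoxymethoxy)-2-[2-methoxy-4-(methoxymethoxy)phenyl]-8-[(2R)-5-methyl-2-(prop-1-en-2-yl)-5-(triethylsilyloxy)hexyl]chroman-4-one | C=C(C)[C@H](CCC(C)(C)O[Si](CC)(CC)CC)Cc1c(OCOC)cc(OCOC)c2c1O[C@H](c1ccc(OCOC)cc1OC)CC2=O | intermediate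
22 | (2S)-5,7-dihydroxy-2-(4-hydroxy-2-methoxyphenyl)-8-[(2R)-5-hydroxy-5-methyl-2-(prop-1-en-2-yl)hexyl]chroman-4-one | C=C(C)[C@H](CCC(C)(C)O)Cc1c(O)cc(O)c2c1O[C@H](c1ccc(O)cc1OC)CC2=O | target

## Step count and risk

Total: 17 steps. Longest linear sequence: 13 steps (steps 1–3 or 4–6, then 7–13 and 15–17).

**Step 7 (key step).** The quinone methide may be captured by the phenoxide of its own precursor, by sulfinate or by the amine faster than by the enamine, because an unsubstituted methide is very electrophilic while the enamine concentration is low; this would lead to oligomerisation and catalyst N-alkylation. A second risk is partial loss of configuration at C2'' through the open hydroxy-aldehyde form before oxidation. The fallback replaces the catalytic enamine by a stoichiometric auxiliary enolate. Aldehyde 8 would be oxidised (NaClO2, NaH2PO4, 2-methyl-2-butene) to 5-methyl-5-(triethylsilyloxy)hexanoic acid F1. This would be coupled through its pivaloyl mixed anhydride (Et3N, LiCl) with (4S)-4-benzyl-1,3-oxazolidin-2-one to the imide (4S)-4-benzyl-3-[5-methyl-5-(triethylsilyloxy)hexanoyl]-1,3-oxazolidin-2-one F2. Its sodium enolate (NaN(SiMe3)2, THF, −78 °C) would be treated with the sodium phenoxide of 4 (NaH), which releases 9 on warming. Addition on the enolate face opposite the benzyl group should give the (2R) adduct (4S)-4-benzyl-3-[(2R)-2-{[2-hydroxy-4,6-bis(methoxymethoxy)phenyl]methyl}-5-methyl-5-(triethylsilyloxy)hexanoyl]-1,3-oxazolidin-2-one F3. Its phenoxide acylates itself on warming and expels the auxiliary, so the route is rejoined at lactone 11.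

**Step 16.** Facial selectivity may be poor, and the selectivity reached may erode as the reversible addition approaches equilibrium, because the chalcone lacks an activating ester, the phenol is hindered by C8, and the electron-rich ring B makes re-opening easy. The fallback gives up enantioselective closure for a catalyst-controlled resolution. From 20, NaOAc in refluxing EtOH would give the C2-epimeric flavanone mixture F4. Asymmetric transfer hydrogenation with RuCl(p-cymene)[(R,R)-TsDPEN] in HCO2H/Et3N should then reduce the (2R) epimer preferentially to the (2R,4R)-cis-flavan-4-ol F5. The unreduced ketone is 21, separated by chromatography; F5 can be re-oxidised and re-equilibrated.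

**Step 17.** Brønsted acid may add the C7 hydroxyl across the isopropenyl group, solvolyse the tertiary alcohol or epimerise C2 by ionisation of the benzylic C2–O1 bond, all favoured by the time needed to cleave the least labile acetal on O7. The fallback avoids protic acid. From 21, TMSOTf and 2,2'-bipyridyl in MeCN at 0 °C would convert the three aryl acetals into aryl silyl ethers, giving the tris(trimethylsilyl) ether F6. Pyridine-buffered HF·pyridine in THF would then remove all four silyl groups and give 22.

**Step 10.** Methylenation may stall, because the phenol is converted to a titanium aryloxide and the ketone can hide as its hemiketal; prolonged heating to compensate could epimerise C2''. The fallback is a Peterson olefination. From 13, Me3SiCH2Li with CeCl3 in THF at −78 °C would add without enolisation to give the β-hydroxysilane (3R)-3-{[2-hydroxy-4,6-bis(methoxymethoxy)phenyl]methyl}-2,6-dimethyl-6-(triethylsilyloxy)-1-(trimethylsilyl)heptan-2-ol F7. Elimination with KH in THF would return the route to 14.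

## Further compounds

F1 | step 7 | 5-methyl-5-(triethylsilyloxy)hexanoic acid | CC[Si](CC)(CC)OC(C)(C)CCCC(=O)O
F2 | step 7 | (4S)-4-benzyl-3-[5-methyl-5-(triethylsilyloxy)hexanoyl]-1,3-oxazolidin-2-one | CC[Si](CC)(CC)OC(C)(C)CCCC(=O)N1[C@@H](Cc2ccccc2)COC1=O
F3 | step 7 | (4S)-4-benzyl-3-[(2R)-2-{[2-hydroxy-4,6-bis(methoxymethoxy)phenyl]methyl}-5-methyl-5-(triethylsilyloxy)hexanoyl]-1,3-oxazolidin-2-one | O=C1OC[C@H](Cc2ccccc2)N1C(=O)[C@@H](Cc1c(O)cc(OCOC)cc1OCOC)CCC(C)(C)O[Si](CC)(CC)CC
F4 | step 16 | 5,7-bis(methoxymethoxy)-2-[2-methoxy-4-(methoxymethoxy)phenyl]-8-[(2R)-5-methyl-2-(prop-1-en-2-yl)-5-(triethylsilyloxy)hexyl]chroman-4-one, mixture of C2 epimers | C=C(C)[C@H](CCC(C)(C)O[Si](CC)(CC)CC)Cc1c(OCOC)cc(OCOC)c2c1OC(c1ccc(OCOC)cc1OC)CC2=O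
F5 | step 16 | (2R,4R)-5,7-bis(methoxymethoxy)-2-[2-methoxy-4-(methoxymethoxy)phenyl]-8-[(2R)-5-methyl-2-(prop-1-en-2-yl)-5-(triethylsilyloxy)hexyl]chroman-4-ol | C=C(C)[C@H](CCC(C)(C)O[Si](CC)(CC)CC)Cc1c(OCOC)cc(OCOC)c2c1O[C@@H](c1ccc(OCOC)cc1OC)C[C@H]2O
F6 | step 17 | (2S)-2-[2-methoxy-4-(trimethylsilyloxy)phenyl]-8-[(2R)-5-methyl-2-(prop-1-en-2-yl)-5-(triethylsilyloxy)hexyl]-5,7-bis(trimethylsilyloxy)chroman-4-one | C=C(C)[C@H](CCC(C)(C)O[Si](CC)(CC)CC)Cc1c(O[Si](C)(C)C)cc(O[Si](C)(C)C)c2c1O[C@H](c1ccc(O[Si](C)(C)C)cc1OC)CC2=O
F7 | step 10 | (3R)-3-{[2-hydroxy-4,6-bis(methoxymethoxy)phenyl]methyl}-2,6-dimethyl-6-(triethylsilyloxy)-1-(trimethylsilyl)heptan-2-ol (carbinol epimers) | C[Si](C)(C)CC(C)(O)[C@@H](Cc1c(O)cc(OCOC)cc1OCOC)CCC(C)(C)O[Si](CC)(CC)CC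
A1 | alternative 1 | 2-[(2R)-5-methyl-2-(prop-1-en-2-yl)-5-(triethylsilyloxy)hexyl]-3-(triisopropylsilyloxy)-5-[2-(trimethylsilyl)ethoxy]phenol | C=C(C)[C@H](CCC(C)(C)O[Si](CC)(CC)CC)Cc1c(O)cc(OCC[Si](C)(C)C)cc1O[Si](C(C)C)(C(C)C)C(C)C
A2 | alternative 1 | triisopropyl{[(4R)-7-methyl-4-(prop-1-en-2-yl)-7-(triethylsilyloxy)oct-1-yn-1-yl]oxy}silane | C=C(C)[C@H](CCC(C)(C)O[Si](CC)(CC)CC)CC#CO[Si](C(C)C)(C(C)C)C(C)C
A3 | alternative 1 | 3-[2-(trimethylsilyl)ethoxy]cyclobut-2-en-1-one | O=C1C=C(OCC[Si](C)(C)C)C1
A4 | alternative 1 | (R)-limonene | CC1=CC[C@@H](CC1)C(C)=C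
A5 | alternative 2 | (2S,4S)-2,4-cis-4-methoxy-5,7-bis(methoxymethoxy)-2-(4-hydroxy-2-methoxyphenyl)-8-[(2R)-5-hydroxy-5-methyl-2-(prop-1-en-2-yl)hexyl]chromane | C=C(C)[C@H](CCC(C)(C)O)Cc1c(OCOC)cc(OCOC)c2c1O[C@H](c1ccc(O)cc1OC)C[C@@H]2OC
A6 | alternative 2 | 2-hydroxy-3-[(2R)-5-hydroxy-5-methyl-2-(prop-1-en-2-yl)hexyl]-4,6-bis(methoxymethoxy)benzaldehyde | C=C(C)[C@H](CCC(C)(C)O)Cc1c(O)c(C=O)c(OCOC)cc1OCOC
A7 | alternative 2 | 4-ethenyl-3-methoxyphenol | C=Cc1ccc(O)cc1OC
A8 | alternative 2 | 2-[(2R)-5-hydroxy-5-methyl-2-(prop-1-en-2-yl)hexyl]-6-(methoxymethylidene)-3,5-bis(methoxymethoxy)cyclohexa-2,4-dien-1-one | C=C(C)[C@H](CCC(C)(C)O)CC1=C(OCOC)C=C(OCOC)C(=COC)C1=O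
A9 | alternative 3 | (2S)-2-[2-methoxy-4-(triisopropylsilyloxy)phenyl]-8-[(2R)-5-methyl-2-(prop-1-en-2-yl)-5-(triethylsilyloxy)hexyl]-5,7-bis(triisopropylsilyloxy)chroman-4-one | C=C(C)[C@H](CCC(C)(C)O[Si](CC)(CC)CC)Cc1c(O[Si](C(C)C)(C(C)C)C(C)C)cc(O[Si](C(C)C)(C(C)C)C(C)C)c2c1O[C@H](c1ccc(O[Si](C(C)C)(C(C)C)C(C)C)cc1OC)CC2=O
A10 | alternative 3 | 2-diazo-1-{2-{[2-methoxy-4-(triisopropylsilyloxy)phenyl]methoxy}-3-[(2R)-5-methyl-2-(prop-1-en-2-yl)-5-(triethylsilyloxy)hexyl]-4,6-bis(triisopropylsilyloxy)phenyl}ethan-1-one | C=C(C)[C@H](CCC(C)(C)O[Si](CC)(CC)CC)Cc1c(O[Si](C(C)C)(C(C)C)C(C)C)cc(O[Si](C(C)C)(C(C)C)C(C)C)c(C(=O)C=[N+]=[N-])c1OCc1ccc(O[Si](C(C)C)(C(C)C)C(C)C)cc1OC
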